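Five numbers and one choice are asked, and the choice is the way in.

| flask | starting material | coupling partner | remark | time |
|---|---|---|---|---|
| noon | 20 mM | 1.1 equiv | run made earlier |  |
| dusk | 30 mM | 1.1 equiv | run made earlier |  |
| zeta | 20 mM (in portions, 5, over 50 s) | 1.10 equiv | first portion at the start, last at 50 s | 2.0 min |
| gamma | 20 mM | 1.10 equiv | everything together at the start | 2.0 min |
| delta | 20 mM (fed, over 50 s) | 1.10 equiv | all else is in the flask from the start; the feed brings no volume worth counting | 2.0 min |
| epsilon | 20 mM | 1.10 equiv (fed, over 50 s) | all else is in the flask from the start; the feed brings no volume worth counting | 2.0 min |
| theta | 20 mM (fed, over 12 s) | 1.10 equiv | all else is in the flask from the start; the feed brings no volume worth counting | 2.0 min |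

| run | time / s | side product / % | mono adduct / % |
|---|---|---|---|
| noon | 20.0 | 50.7 | 3.8 |
| noon | 40.0 | 52.7 | 1.5 |
| noon | 50.0 | 54.0 | 2.0 |
| noon | 80.0 | 56.3 | 1.3 |
| dusk | 10.0 | 45.2 | 7.0 |
| dusk | 15.0 | 50.4 | 4.1 |
| dusk | 40.0 | 55.8 | 1.2 |

(scatter of a reading: 1 percentage point)

- the flask that comes out highest in amount of side product, in percent of the starting material charged; "all alike" if 1.5 percentage points covers them all (zeta / gamma / delta / epsilon / theta / all alike)
- amount of side product at the end, in percent of the starting material charged, zeta
- amount of side product at the end, in percent of the starting material charged, gamma
- amount of side product at the end, in percent of the starting material charged, delta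
- amount of side product at the end, in percent of the starting material charged, epsilon
- amount of side product at the end, in percent of the starting material charged, theta

- percent here means starting material units held: one side product counts as two
- what may be going on: coupling partner + other mono adduct -> double product; starting material + mono adduct -> side product; starting material + coupling partner -> mono adduct; starting material + coupling partner -> other mono adduct; coupling partner -> decomposition product; coupling partner + mono adduct -> double product

Turn the choice round. One way to "all alike" is a feed short against the reaction itself. But the noon run already read 90.1% of its latest side product at 20.0 s. The slow feeds take 50 s, which is longer by a factor of 2.50. So the slow feeds are not short against the reaction. The 12 s feed is shorter than those 20.0 s, so theta should stay near the batch.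

On the list of what may be going on, mono adduct goes to side product with starting material and to double product with coupling partner. At a fixed selectivity factor, the odds of that split follow [starting material]/[coupling partner].

Now replace the falling [coupling partner] curve by its mean. Take it as a straight fall from the charge to nothing. That gives 11.0 mM, the feed mean: the mean [coupling partner] reckoned for a steady feed of starting material, half the charge.

Suppose fed starting material reacts about as it arrives, so that [starting material] goes as one over the feed mean. The odds of the mono adduct split then go as one over its square, at fixed feed time, starting material charge and selectivity factor. Feeding coupling partner reverses this, so epsilon should end above the 56.3% of noon. This reckoning gives a direction, not figures.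

The forecast put epsilon highest at 61%, with gamma 56.5%, theta 54%, zeta 47% and delta 45%: “Feeding CP keeps SM in excess”.

epsilon came out highest at 60.8%, with gamma 55.0%, theta 53.2%, delta 46.8% and zeta 45.3%.

    coupling partner + other mono adduct → double product (k = 2.60 L mol⁻¹ s⁻¹)
    starting material + mono adduct → side product (k = 29.0 L mol⁻¹ s⁻¹)
    starting material + coupling partner → mono adduct (k = 5.00 L mol⁻¹ s⁻¹)
    starting material + coupling partner → other mono adduct (k = 3.90 L mol⁻¹ s⁻¹)
    coupling partner → decomposition product (k = 1.30 × 10⁻⁴ s⁻¹)
    coupling partner + mono adduct → double product (k = 6.40 L mol⁻¹ s⁻¹)

In delta, the mean [coupling partner] over the first 50 s was 13.0 mM, against the feed mean of 11.0 mM.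

Take zeta's portions as a steady feed. One side product holds two units, so 45.3% means about 0.293 of first additions ended there. The equations send 0.562 of first additions to mono adduct, so the odds of its split in zeta were about 1.09. Zeta's neighbour with 1.90 equiv of coupling partner has a feed mean of 19.0 mM. The square rule cuts the odds to 0.366, which is 26.2% side product. The neighbour computes to 23.5%.

(All runs are calculated with constants of no real substance, and the scatter is random.)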